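**Retrosynthetic overview**
1. Target ⇒ Heck disconnection of the (E)-styryl bond: vinylcyclohexene 20 + 8-iodo-5,7-dimethoxycoumarin 3. Both coumarin bicycles come intact from 5,7-dimethoxycoumarin and are never rebuilt.
2. 20 ⇒ aldehyde 19 (Wittig) ⇒ aldehyde 17 by enolate methylation anti to the aryl group, so the benzylic centre sets the quaternary centre.
3. 17 ⇒ acid 14 ⇒ ring-closing metathesis of dienoic acid 13. The cyclohexene is the only ring formed in the route.
4. 13 ⇒ Ireland–Claisen rearrangement of ester 10 (C–O to C–C chirality transfer), made from allylic alcohol (S)-6 and acid 9.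
5. (S)-6 ⇒ ketoreductase reduction of the achiral enone 5 (first stereocentre) ⇒ Heck reaction of 3 with methyl vinyl ketone.

Assumption: Ar = 5,7-dimethoxy-2-oxo-2H-chromen-8-yl; only discrete compounds of telescoped operations are numbered as non-isolated intermediates (not enolates, ylide adducts or organopalladium species).

**Route**

Step 1
Reactants: 1 5,7-dimethoxy-2H-chromen-2-one (5,7-dimethoxycoumarin); 2 N-iodosuccinimide
Product: 3 8-iodo-5,7-dimethoxy-2H-chromen-2-one
Conditions: NIS (1.05 eq), TFA (10 mol %), MeCN, 0 °C → rt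
Reagents that add atoms: N-iodosuccinimide, O=C1CCC(=O)N1I
Why: Electrophilic aromatic iodination (SEAr) is expected at C8, by analogy with 5,7-dimethoxyflavones, and the regiochemistry is checked by NOE of the remaining 6-H to both OMe groups.

Step 2
Reactants: 3 8-iodo-5,7-dimethoxy-2H-chromen-2-one; 4 but-3-en-2-one (methyl vinyl ketone)
Product: 5 5,7-dimethoxy-8-[(E)-3-oxobut-1-en-1-yl]-2H-chromen-2-one
Conditions: Pd(OAc)2 (5 mol %), P(o-tol)3 (10 mol %), Et3N, MeCN, 80 °C
Reagents that add atoms: but-3-en-2-one, CC(=O)C=C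
Why: Mizoroki–Heck reaction of an aryl iodide with an electron-poor terminal alkene gives the (E)-enone selectively.

Step 3
Reactants: 5 5,7-dimethoxy-8-[(E)-3-oxobut-1-en-1-yl]-2H-chromen-2-one
Product: 6 8-[(1E,3S)-3-hydroxybut-1-en-1-yl]-5,7-dimethoxy-2H-chromen-2-one
Conditions: (S)-selective ketoreductase (Prelog-type NADH-dependent alcohol dehydrogenase), NAD+ (cat.), i-PrOH (15 % v/v), phosphate buffer pH 7, DMSO (5 %), 30 °C
Reagents that add atoms: none
Why: Asymmetric biocatalytic carbonyl reduction: the ketoreductase delivers hydride to the re face of the methyl ketone (methyl in the small pocket, styryl in the large one), creating the first stereocentre as the (S)-allylic alcohol with isopropanol-coupled cofactor recycling.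

Step 4
Reactants: 7 5-oxohexanoic acid; 8 methyltriphenylphosphonium bromide
Product: 9 5-methylhex-5-enoic acid
Conditions: Ph3PCH3Br (2.3 eq), KOt-Bu (3.4 eq), THF, 0 °C → rt; aq. HCl work-up
Reagents that add atoms: methyltriphenylphosphonium bromide, C[P+](c1ccccc1)(c1ccccc1)c1ccccc1.[Br-]
Why: Wittig methylenation of the ketone proceeds on the carboxylate salt and gives the 1,1-disubstituted alkene needed later for ring closure.

Step 5
Reactants: 6 8-[(1E,3S)-3-hydroxybut-1-en-1-yl]-5,7-dimethoxy-2H-chromen-2-one; 9 5-methylhex-5-enoic acid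
Product: 10 (2S,3E)-4-Ar-but-3-en-2-yl 5-methylhex-5-enoate
Conditions: DCC, DMAP (cat.), CH2Cl2, 0 °C → rt; chromatography on Et3N-deactivated silica
Reagents that add atoms: none
Why: Steglich esterification acylates the secondary allylic alcohol under neutral conditions with retention, so the C–O stereocentre is not ionised.

Step 6
Reactants: 10 (2S,3E)-4-Ar-but-3-en-2-yl 5-methylhex-5-enoate
Product: 13 (3R,4E)-3-Ar-2-(3-methylbut-3-en-1-yl)hex-4-enoic acid (2-epimers), via silyl ketene acetal 11 (not isolated), via trimethylsilyl ester 12 (not isolated)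
Conditions: LiHMDS (1.3 eq), TMSCl–Et3N (3 eq), toluene–THF, −78 °C → rt, then 60 °C; 1 M HCl work-up
Reagents that add atoms: none
Why: Ireland–Claisen rearrangement: the silyl ketene acetal reacts through a chair transition state with the carbinol methyl equatorial, so the (S)-C–O centre is relayed suprafacially to the (R)-benzylic carbon with an (E)-propenyl group, while the α-carbon forms as an inconsequential epimer mixture.

Step 7
Reactants: 13 (3R,4E)-3-Ar-2-(3-methylbut-3-en-1-yl)hex-4-enoic acid (2-epimers)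
Product: 14 (2R)-2-Ar-4-methylcyclohex-3-ene-1-carboxylic acid (1-epimers)
Conditions: Grubbs II catalyst (5 mol %), CH2Cl2, 40 °C
Reagents that add atoms: none
Why: Ring-closing metathesis joins the isopropenyl and propenyl termini into the trisubstituted cyclohexene with loss of propene, leaving the benzylic stereocentre and the metathesis-inert coumarin C3=C4 bond untouched.

Step 8
Reactants: 14 (2R)-2-Ar-4-methylcyclohex-3-ene-1-carboxylic acid (1-epimers); 15 1-chloro-N,N,2-trimethylprop-1-en-1-amine (Ghosez's reagent)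
Product: 16 (2R)-2-Ar-4-methylcyclohex-3-ene-1-carbonyl chloride (1-epimers)
Conditions: Ghosez's reagent (1.2 eq), CH2Cl2, 0 °C → rt; concentrate and use crude
Reagents that add atoms: 1-chloro-N,N,2-trimethylprop-1-en-1-amine, CC(C)=C(Cl)N(C)C
Why: Acid chloride formation with the chloroenamine is neutral, avoiding HCl and Vilsmeier species that could attack the trisubstituted alkene or the electron-rich arene.

Step 9
Reactants: 16 (2R)-2-Ar-4-methylcyclohex-3-ene-1-carbonyl chloride (1-epimers)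
Product: 17 (2R)-2-Ar-4-methylcyclohex-3-ene-1-carbaldehyde (1-epimers)
Conditions: LiAlH(Ot-Bu)3 (1.1 eq), THF, −78 °C
Reagents that add atoms: none
Why: Partial hydride reduction: LiAlH(Ot-Bu)3 at −78 °C reduces acid chlorides to aldehydes and leaves the coumarin lactone and the aldehyde itself alone.

Step 10
Reactants: 17 (2R)-2-Ar-4-methylcyclohex-3-ene-1-carbaldehyde (1-epimers); 18 iodomethane
Product: 19 (1S,2S)-2-Ar-1,4-dimethylcyclohex-3-ene-1-carbaldehyde
Conditions: KOt-Bu (1.2 eq) added to 17 and MeI (3 eq), THF, −20 → 0 °C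
Reagents that add atoms: iodomethane, CI
Why: Enolate C-alkylation: both epimers converge on one potassium enolate, which is methylated anti to the bulky pseudoaxial aryl group on the neighbouring carbon (1,2-induction), giving the quaternary centre with methyl trans and formyl cis to the aryl group.

Step 11
Reactants: 19 (1S,2S)-2-Ar-1,4-dimethylcyclohex-3-ene-1-carbaldehyde; 8 methyltriphenylphosphonium bromide
Product: 20 8-[(1R,6R)-6-ethenyl-3,6-dimethylcyclohex-2-en-1-yl]-5,7-dimethoxy-2H-chromen-2-one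
Conditions: Ph3PCH3Br (1.5 eq), KOt-Bu (1.4 eq), THF, 0 °C → rt
Reagents that add atoms: methyltriphenylphosphonium bromide, C[P+](c1ccccc1)(c1ccccc1)c1ccccc1.[Br-]
Why: Wittig methylenation of a non-enolisable neopentyl aldehyde is much faster than any attack of the ylide on the electron-rich coumarin lactone and affects no stereocentre.

Step 12
Reactants: 20 8-[(1R,6R)-6-ethenyl-3,6-dimethylcyclohex-2-en-1-yl]-5,7-dimethoxy-2H-chromen-2-one; 3 8-iodo-5,7-dimethoxy-2H-chromen-2-one
Product: 21 8-[(E)-2-[(1R,2R)-2-Ar-1,4-dimethylcyclohex-3-en-1-yl]ethenyl]-5,7-dimethoxy-2H-chromen-2-one (target)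
Conditions: Pd(OAc)2 (10 mol %), P(o-tol)3 (20 mol %), Et3N, DMF, 100 °C
Reagents that add atoms: none
Why: Mizoroki–Heck reaction: aryl–Pd adds to the terminal vinyl carbon and β-hydride elimination can only occur toward the benzylic CH2 because the other neighbour is quaternary, giving the (E)-styryl link without touching either stereocentre or the ring alkene.

**Compound list**

1 | 5,7-dimethoxy-2H-chromen-2-one | COc1cc(OC)c2ccc(=O)oc2c1 | starting material
2 | N-iodosuccinimide | O=C1CCC(=O)N1I | starting material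
3 | 8-iodo-5,7-dimethoxy-2H-chromen-2-one | COc1cc(OC)c2ccc(=O)oc2c1I | intermediate
4 | but-3-en-2-one | CC(=O)C=C | starting material
5 | 5,7-dimethoxy-8-[(E)-3-oxobut-1-en-1-yl]-2H-chromen-2-one | COc1cc(OC)c2ccc(=O)oc2c1/C=C/C(C)=O | intermediate
6 | 8-[(1E,3S)-3-hydroxybut-1-en-1-yl]-5,7-dimethoxy-2H-chromen-2-one | COc1cc(OC)c2ccc(=O)oc2c1/C=C/[C@H](C)O | intermediate
7 | 5-oxohexanoic acid | CC(=O)CCCC(=O)O | starting material
8 | methyltriphenylphosphonium bromide | C[P+](c1ccccc1)(c1ccccc1)c1ccccc1.[Br-] | starting material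
9 | 5-methylhex-5-enoic acid | C=C(C)CCCC(=O)O | intermediate
10 | (2S,3E)-4-(5,7-dimethoxy-2-oxo-2H-chromen-8-yl)but-3-en-2-yl 5-methylhex-5-enoate | COc1cc(OC)c2ccc(=O)oc2c1/C=C/[C@H](C)OC(=O)CCCC(C)=C | intermediate
11 | 8-[(1E,3S)-3-({5-methyl-1-[(trimethylsilyl)oxy]hexa-1,5-dien-1-yl}oxy)but-1-en-1-yl]-5,7-dimethoxy-2H-chromen-2-one (silyl ketene acetal) | COc1cc(OC)c2ccc(=O)oc2c1/C=C/[C@H](C)OC(O[Si](C)(C)C)=CCCC(C)=C | intermediate (not isolated)
12 | trimethylsilyl (3R,4E)-3-(5,7-dimethoxy-2-oxo-2H-chromen-8-yl)-2-(3-methylbut-3-en-1-yl)hex-4-enoate (2-epimers) | C/C=C/[C@H](C(CCC(C)=C)C(=O)O[Si](C)(C)C)c1c(OC)cc(OC)c2ccc(=O)oc12 | intermediate (not isolated)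
13 | (3R,4E)-3-(5,7-dimethoxy-2-oxo-2H-chromen-8-yl)-2-(3-methylbut-3-en-1-yl)hex-4-enoic acid (2-epimers) | C/C=C/[C@H](C(CCC(C)=C)C(=O)O)c1c(OC)cc(OC)c2ccc(=O)oc12 | intermediate
14 | (2R)-2-(5,7-dimethoxy-2-oxo-2H-chromen-8-yl)-4-methylcyclohex-3-ene-1-carboxylic acid (1-epimers) | OC(=O)C1CCC(C)=C[C@H]1c1c(OC)cc(OC)c2ccc(=O)oc12 | intermediate
15 | 1-chloro-N,N,2-trimethylprop-1-en-1-amine | CC(C)=C(Cl)N(C)C | starting material
16 | (2R)-2-(5,7-dimethoxy-2-oxo-2H-chromen-8-yl)-4-methylcyclohex-3-ene-1-carbonyl chloride (1-epimers) | O=C(Cl)C1CCC(C)=C[C@H]1c1c(OC)cc(OC)c2ccc(=O)oc12 | intermediate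
17 | (2R)-2-(5,7-dimethoxy-2-oxo-2H-chromen-8-yl)-4-methylcyclohex-3-ene-1-carbaldehyde (1-epimers) | O=CC1CCC(C)=C[C@H]1c1c(OC)cc(OC)c2ccc(=O)oc12 | intermediate
18 | iodomethane | CI | starting material
19 | (1S,2S)-2-(5,7-dimethoxy-2-oxo-2H-chromen-8-yl)-1,4-dimethylcyclohex-3-ene-1-carbaldehyde | O=C[C@@]1(C)CCC(C)=C[C@H]1c1c(OC)cc(OC)c2ccc(=O)oc12 | intermediate
20 | 8-[(1R,6R)-6-ethenyl-3,6-dimethylcyclohex-2-en-1-yl]-5,7-dimethoxy-2H-chromen-2-one | C=C[C@@]1(C)CCC(C)=C[C@H]1c1c(OC)cc(OC)c2ccc(=O)oc12 | intermediate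
21 | 8-[(E)-2-[(1R,2R)-2-(5,7-dimethoxy-2-oxo-2H-chromen-8-yl)-1,4-dimethylcyclohex-3-en-1-yl]ethenyl]-5,7-dimethoxy-2H-chromen-2-one | COc1cc(OC)c2ccc(=O)oc2c1/C=C/[C@@]1(C)CCC(C)=C[C@H]1c1c(OC)cc(OC)c2ccc(=O)oc12 | target

**Totals**
Total step count: 12. Longest linear sequence: 11 steps (1, 2, 3, 5, 6, 7, 8, 9, 10, 11, 12); step 4 is a side branch.

**Three steps most likely to fail**

Step 6 (Ireland–Claisen). The risks are attack of the amide base on the coumarin and a slow rearrangement onto a carbon carrying a di-ortho-substituted aryl group. The fallback sets out from 3 and builds both stereocentres by a catalytic asymmetric Diels–Alder reaction instead of the sigmatropic relay. Heck coupling of 3 with 2-methylbut-3-en-2-ol gives the tertiary allylic alcohol 8-[(E)-3-hydroxy-3-methylbut-1-en-1-yl]-5,7-dimethoxy-2H-chromen-2-one F1. Dehydration with catalytic p-TsOH in warm toluene gives the diene 5,7-dimethoxy-8-[(E)-3-methylbuta-1,3-dien-1-yl]-2H-chromen-2-one F2. F2 then reacts with methacrolein under a chiral oxazaborolidinium triflimide Lewis acid (CH2Cl2, −78 to −40 °C). The aryl-bearing diene terminus bonds to the α-carbon ("ortho/para" regiochemistry) and the endo mode puts the formyl group cis to the aryl group. The catalyst enantiomer is chosen to give the (1S,2S) adduct, and the minor exo diastereomer is removed by chromatography. The fallback comes back to the route at 19.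

Step 10 (α-methylation of the aldehyde). The risks are O-methylation, aldol side reactions and incomplete facial selectivity. The fallback sets out from 14 and moves the alkylation to the carboxylic ester level, where lithium enolates C-alkylate cleanly. Esterification of 14 with 2-(trimethylsilyl)ethanol (DCC, DMAP) gives 2-(trimethylsilyl)ethyl (2R)-2-Ar-4-methylcyclohex-3-ene-1-carboxylate F3. LDA (THF, −78 °C) followed by MeI/DMPU methylates the ester enolate anti to the aryl group and gives 2-(trimethylsilyl)ethyl (1S,2S)-2-Ar-1,4-dimethylcyclohex-3-ene-1-carboxylate F4. TBAF cleaves the silylethyl group remotely from the hindered carbonyl and gives (1S,2S)-2-Ar-1,4-dimethylcyclohex-3-ene-1-carboxylic acid F5. Ghosez's reagent 15 converts it to (1S,2S)-2-Ar-1,4-dimethylcyclohex-3-ene-1-carbonyl chloride F6, and LiAlH(Ot-Bu)3 at −78 °C reduces F6 to the aldehyde. The fallback comes back to the route at 19.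

Step 12 (final Heck reaction). The risk is slow insertion between a di-ortho-substituted aryl–Pd species and a vinyl group on a congested quaternary carbon. The fallback sets out from 19 and replaces the Heck reaction by a Suzuki–Miyaura coupling of a preformed (E)-alkenylboronate. Ohira–Bestmann homologation of 19 (dimethyl (1-diazo-2-oxopropyl)phosphonate, K2CO3, MeOH) gives the alkyne 8-[(1R,6S)-6-ethynyl-3,6-dimethylcyclohex-2-en-1-yl]-5,7-dimethoxy-2H-chromen-2-one F7. Zirconocene hydrochloride-catalysed syn-hydroboration with pinacolborane gives the boronate 5,7-dimethoxy-8-[(1R,6R)-3,6-dimethyl-6-[(E)-2-(4,4,5,5-tetramethyl-1,3,2-dioxaborolan-2-yl)ethenyl]cyclohex-2-en-1-yl]-2H-chromen-2-one F8. Coupling of F8 with 3 (Pd(dppf)Cl2, K3PO4, dioxane–water, 80 °C; acidic work-up to re-close any opened lactone) proceeds with retention of the (E)-geometry. The fallback comes back to the route at 21.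

**Further compounds**
F1 | step 6 | 8-[(E)-3-hydroxy-3-methylbut-1-en-1-yl]-5,7-dimethoxy-2H-chromen-2-one | COc1cc(OC)c2ccc(=O)oc2c1/C=C/C(C)(C)O
F2 | step 6 | 5,7-dimethoxy-8-[(E)-3-methylbuta-1,3-dien-1-yl]-2H-chromen-2-one | COc1cc(OC)c2ccc(=O)oc2c1/C=C/C(C)=C
F3 | step 10 | 2-(trimethylsilyl)ethyl (2R)-2-(5,7-dimethoxy-2-oxo-2H-chromen-8-yl)-4-methylcyclohex-3-ene-1-carboxylate (1-epimers) | C[Si](C)(C)CCOC(=O)C1CCC(C)=C[C@H]1c1c(OC)cc(OC)c2ccc(=O)oc12
F4 | step 10 | 2-(trimethylsilyl)ethyl (1S,2S)-2-(5,7-dimethoxy-2-oxo-2H-chromen-8-yl)-1,4-dimethylcyclohex-3-ene-1-carboxylate | C[Si](C)(C)CCOC(=O)[C@@]1(C)CCC(C)=C[C@H]1c1c(OC)cc(OC)c2ccc(=O)oc12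
F5 | step 10 | (1S,2S)-2-(5,7-dimethoxy-2-oxo-2H-chromen-8-yl)-1,4-dimethylcyclohex-3-ene-1-carboxylic acid | OC(=O)[C@@]1(C)CCC(C)=C[C@H]1c1c(OC)cc(OC)c2ccc(=O)oc12
F6 | step 10 | (1S,2S)-2-(5,7-dimethoxy-2-oxo-2H-chromen-8-yl)-1,4-dimethylcyclohex-3-ene-1-carbonyl chloride | O=C(Cl)[C@@]1(C)CCC(C)=C[C@H]1c1c(OC)cc(OC)c2ccc(=O)oc12
F7 | step 12 | 8-[(1R,6S)-6-ethynyl-3,6-dimethylcyclohex-2-en-1-yl]-5,7-dimethoxy-2H-chromen-2-one | C#C[C@@]1(C)CCC(C)=C[C@H]1c1c(OC)cc(OC)c2ccc(=O)oc12
F8 | step 12 | 5,7-dimethoxy-8-[(1R,6R)-3,6-dimethyl-6-[(E)-2-(4,4,5,5-tetramethyl-1,3,2-dioxaborolan-2-yl)ethenyl]cyclohex-2-en-1-yl]-2H-chromen-2-one | CC1(C)OB(OC1(C)C)/C=C/[C@@]1(C)CCC(C)=C[C@H]1c1c(OC)cc(OC)c2ccc(=O)oc12
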